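Ring B is cut at C4–C3 and C8a–C1 (tetralin numbering): a [3+3] union of a vanillyl unit, nucleophilic first at its benzylic carbon C4 and then at ring-A carbon C8a (para to C6–OMe), with a C1–C2–C3 unit electrophilic at C3 and C1. The feature exploited is the 1,4-relationship of the C2 carboxyl and the C3 hydroxymethyl: tied as a γ-lactone they give an oxolane-2,4-dione in which C3 is a ketone and C2 carries C1 as a benzylic methyl ether. In one flask the benzylic Grignard reagent adds to C3, then acid ionises C1 and ring B closes on the trans-lactone template, setting C3 and C1 from C2.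

Key step: step 5

Assumption: tetralin numbering of the target (C1–C4, C4a, C8a; ring A fused arene, ring B saturated ring, ring C pendant aryl) is used for every intermediate, and lactone 1, the less common antipode of the D-lactone, is taken as a purchasable chiral-pool compound.

Step 1
Reactants: 1 2,3-O-isopropylidene-L-erythronolactone; 2 3,4,5-tris(benzyloxy)benzaldehyde
Product: 4 (3aS,6aS)-3a-{methoxy[3,4,5-tris(benzyloxy)phenyl]methyl}-2,2-dimethyldihydrofuro[3,4-d][1,3]dioxol-4(3aH)-one (C1 epimer mixture), via lithium aldolate 3 (not isolated)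
Conditions: LiN(SiMe3)2, THF, −78 °C; 2; then MeOTf, −78 → −30 °C
Reagents that add atoms: methyl trifluoromethanesulfonate, COS(=O)(=O)C(F)(F)F
Why: Aldol addition of a lactone lithium enolate (the β-oxygen is held in the cis-fused dioxolane, close to the nodal plane of the enolate, which disfavours β-elimination): the aldehyde can only enter on the convex face because the dioxolane must stay cis-fused, so C2 is created with its oxygen cis to O3 and with fixed absolute configuration, C1 forms as an epimer mixture that converges in step 5, and methyl triflate O-alkylates the aldolate so that C1 is masked for step 3 and armed as a leaving group for step 5.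

Step 2
Reactants: 4 methyl ether acetonide
Product: 5 (3R,4S)-3,4-dihydroxy-3-{methoxy[3,4,5-tris(benzyloxy)phenyl]methyl}oxolan-2-one (cis-diol, C1 epimers)
Conditions: TsOH·H2O (cat.), MeOH, 45 °C
Reagents that add atoms: none
Why: Acid-catalysed transketalisation to the solvent removes the isopropylidene group, while the lactone, the benzyl ethers and the benzylic methyl ether (whose exchange with methanol would be degenerate) persist and no stereocentre is touched.

Step 3
Reactants: 5 cis-diol lactone
Product: 6 (3S)-3-hydroxy-3-{methoxy[3,4,5-tris(benzyloxy)phenyl]methyl}oxolane-2,4-dione (C1 epimers)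
Conditions: IBX, DMSO, 25 °C
Reagents that add atoms: none
Why: IBX oxidation of the secondary C3 carbinol of the cis-1,2-diol should stop at the α-hydroxy ketone without C–C cleavage, the tertiary C2 hydroxyl and the etherified C1 being inert, and the C3 stereocentre is erased on purpose because it is rebuilt in step 5.

Step 4
Reactants: 7 [4-(benzyloxy)-3-methoxyphenyl]methanol
Product: 8 1-(benzyloxy)-4-(chloromethyl)-2-methoxybenzene
Conditions: SOCl2, CH2Cl2, 0 → 25 °C
Reagents that add atoms: thionyl chloride, O=S(Cl)Cl
Why: Chlorodehydroxylation of a benzylic alcohol with thionyl chloride gives the halide needed for magnesium insertion; no stereocentre is involved.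

Step 5
Reactants: 6 oxolane-2,4-dione; 8 benzylic chloride
Product: 11 7-(benzyloxy)-2,3-dihydroxy-6-methoxy-1-[3,4,5-tris(benzyloxy)phenyl]-1,2,3,4-tetrahydronaphthalene-2,3-carbolactone (C2 carbonyl to C3 CH2O, trans-fused; tetralin centres 1S,2S,3R), via benzylic Grignard reagent 9 (not isolated), via ring-open diol 10 (not isolated)
Conditions: 8, Mg, Et2O, 0 °C; 6, t-BuMgCl, CH2Cl2, −78 °C; then 9, −78 °C; then TfOH, −78 → 0 °C
Reagents that add atoms: none
Why: t-BuMgCl first converts the C2 hydroxyl into its chloromagnesium alkoxide, which chelates the C3 ketone, and Grignard reagent 9 then adds to C3 (C4–C3 bond) on the ring face anti to the bulky C1 side chain, so that in 10 the benzyl group is trans to that side chain and the new C3–OH is trans to C2–OH. Triflic acid then ionises the C1 methyl ether to a benzylic cation stabilised by the para-benzyloxy group of ring C, and C8a of ring A, para to the C6 methoxy group, attacks it (C8a–C1 bond) in a Friedel–Crafts alkylation that closes the six-membered ring B in the exo mode with respect to the cationic C1 centre. The closest known reaction types are the Grignard addition to a cyclic α-hydroxy ketone and the acid-mediated cyclisation of trans-2,3-dibenzylbutyrolactones bearing a benzylic oxygen to aryltetralin lactones. C3 is controlled by the C2 stereocentre through the five-membered ring, and C1 by the trans-fused lactone template, which holds the C2 carbonyl and the C3 CH2O carbon pseudo-equatorial so that the aryl group takes the pseudo-equatorial position trans to the C2 carbonyl and cis to C2–OH, both C1 epimers of 6 converging through the planar cation. The step needs addition to the ketone instead of attack on the lactone carbonyl or enolisation (low temperature, lactone carbonyl shielded by the quaternary C2), ring closure at C8a and not at the crowded position between CH2 and OMe, and ring closure faster than a 1,2-shift in the cation (the tethered, electron-rich ring A is placed for six-membered closure).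

Step 6
Reactants: 11 trans-fused lactone
Product: 13 (1S,2S,3R)-7-(benzyloxy)-2,3-dihydroxy-3-(hydroxymethyl)-6-methoxy-1-[3,4,5-tris(benzyloxy)phenyl]-1,2,3,4-tetrahydronaphthalene-2-carboxylic acid, via lithium carboxylate 12 (not isolated)
Conditions: LiOH, THF–H2O, 25 °C; then aq. HCl to pH 3, 0 °C
Reagents that add atoms: lithium hydroxide, [Li+].[OH-]
Why: Hydroxide opens the strained trans-fused γ-lactone by acyl–oxygen cleavage (saponification) and cold acidification should free the acid without relactonisation; C2 and C3 are quaternary and C1 is not acidic, so no centre can epimerise.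

Step 7
Reactants: 13 tetra-O-benzyl acid
Product: 14 (1S,2S,3R)-2,3,7-trihydroxy-3-(hydroxymethyl)-6-methoxy-1-(3,4,5-trihydroxyphenyl)-1,2,3,4-tetrahydronaphthalene-2-carboxylic acid (CNP0174537.1)
Conditions: H2 (1 atm), Pd/C, THF–MeOH, 25 °C
Reagents that add atoms: none
Why: Hydrogenolysis of the four aryl benzyl ethers over palladium on carbon under neutral conditions should free the phenols, leave the aryl methyl ether, the tertiary alcohols and the doubly benzylic C1–H untouched, and give toluene as the only by-product.

Compound list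
1 | 2,3-O-isopropylidene-L-erythronolactone, (3aS,6aS)-2,2-dimethyldihydrofuro[3,4-d][1,3]dioxol-4(3aH)-one | O=C1OC[C@@H]2OC(C)(C)O[C@H]12 | starting material
2 | 3,4,5-tris(benzyloxy)benzaldehyde | O=Cc1cc(OCc2ccccc2)c(OCc2ccccc2)c(OCc2ccccc2)c1 | starting material
3 | lithium alkoxide of the aldol adduct of 1 and 2 (new C–C bond on the convex face; C1 epimers) | O=C1OC[C@@H]2OC(C)(C)O[C@]12C([O-])c1cc(OCc2ccccc2)c(OCc2ccccc2)c(OCc2ccccc2)c1.[Li+] | intermediate
4 | (3aS,6aS)-3a-{methoxy[3,4,5-tris(benzyloxy)phenyl]methyl}-2,2-dimethyldihydrofuro[3,4-d][1,3]dioxol-4(3aH)-one (C1 epimers) | O=C1OC[C@@H]2OC(C)(C)O[C@]12C(OC)c1cc(OCc2ccccc2)c(OCc2ccccc2)c(OCc2ccccc2)c1 | intermediate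
5 | (3R,4S)-3,4-dihydroxy-3-{methoxy[3,4,5-tris(benzyloxy)phenyl]methyl}oxolan-2-one (cis-diol; C1 epimers) | O=C1OC[C@H](O)[C@@]1(O)C(OC)c1cc(OCc2ccccc2)c(OCc2ccccc2)c(OCc2ccccc2)c1 | intermediate
6 | (3S)-3-hydroxy-3-{methoxy[3,4,5-tris(benzyloxy)phenyl]methyl}oxolane-2,4-dione (C1 epimers) | O=C1OCC(=O)[C@@]1(O)C(OC)c1cc(OCc2ccccc2)c(OCc2ccccc2)c(OCc2ccccc2)c1 | intermediate
7 | [4-(benzyloxy)-3-methoxyphenyl]methanol | COc1cc(CO)ccc1OCc1ccccc1 | starting material
8 | 1-(benzyloxy)-4-(chloromethyl)-2-methoxybenzene | COc1cc(CCl)ccc1OCc1ccccc1 | intermediate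
9 | [4-(benzyloxy)-3-methoxybenzyl]magnesium chloride | COc1cc(C[Mg]Cl)ccc1OCc1ccccc1 | intermediate
10 | (3S,4R)-4-[4-(benzyloxy)-3-methoxybenzyl]-3,4-dihydroxy-3-{methoxy[3,4,5-tris(benzyloxy)phenyl]methyl}oxolan-2-one (trans-diol, benzyl trans to the C1 side chain; present as its chloromagnesium alkoxide until the acid is added; C1 epimers) | O=C1OC[C@](O)(Cc2ccc(OCc3ccccc3)c(OC)c2)[C@@]1(O)C(OC)c1cc(OCc2ccccc2)c(OCc2ccccc2)c(OCc2ccccc2)c1 | intermediate
11 | 7-(benzyloxy)-2,3-dihydroxy-6-methoxy-1-[3,4,5-tris(benzyloxy)phenyl]-1,2,3,4-tetrahydronaphthalene-2,3-carbolactone (trans-fused γ-lactone of 13; tetralin centres 1S,2S,3R) | COc1cc2c(cc1OCc1ccccc1)[C@H](c1cc(OCc3ccccc3)c(OCc3ccccc3)c(OCc3ccccc3)c1)[C@@]3(O)C(=O)OC[C@]3(O)C2 | intermediate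
12 | lithium salt of acid 13 | COc1cc2c(cc1OCc1ccccc1)[C@H](c1cc(OCc3ccccc3)c(OCc3ccccc3)c(OCc3ccccc3)c1)[C@@](O)(C(=O)[O-])[C@](O)(CO)C2.[Li+] | intermediate
13 | (1S,2S,3R)-7-(benzyloxy)-2,3-dihydroxy-3-(hydroxymethyl)-6-methoxy-1-[3,4,5-tris(benzyloxy)phenyl]-1,2,3,4-tetrahydronaphthalene-2-carboxylic acid | COc1cc2c(cc1OCc1ccccc1)[C@H](c1cc(OCc3ccccc3)c(OCc3ccccc3)c(OCc3ccccc3)c1)[C@@](O)(C(=O)O)[C@](O)(CO)C2 | intermediate
14 | (1S,2S,3R)-2,3,7-trihydroxy-3-(hydroxymethyl)-6-methoxy-1-(3,4,5-trihydroxyphenyl)-1,2,3,4-tetrahydronaphthalene-2-carboxylic acid | COc1cc2c(cc1O)[C@H](c1cc(O)c(O)c(O)c1)[C@@](O)(C(=O)O)[C@](O)(CO)C2 | target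

Total step count: 7. Longest linear sequence: 6 steps (steps 1, 2, 3, 5, 6, 7 from lactone 1); step 4 is a one-step side branch.

Steps most likely to fail

Step 5. The Grignard reagent may act as a base and enolise the C3 ketone instead of adding. In the acid phase the C1 cation may undergo a 1,2-shift next to the free tertiary C2 hydroxyl, or close ring B with poor facial selectivity, before C8a attacks. The fallback sets out from 6 and 8 and gives up the single-flask sequence. The organocerium reagent made from 9 and anhydrous CeCl3 is added to 6 at −78 °C and diol 10 is isolated. Both tertiary hydroxyls are then silylated (Me3SiOTf, 2,6-lutidine, CH2Cl2) to bis(trimethylsilyl) ether F1. Ring B is closed in a separate step with BF3·OEt2 in CH2Cl2 to silylated lactone F2. The trans-vicinal silyloxy groups cannot trigger a pinacol-type shift and should favour the diaxial arrangement that the lactone template needs. Dilute HCl in THF–H2O removes the silyl groups and the route is rejoined at 11.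

Step 1. The lactone enolate may lose its β-oxygen by elimination before the aldehyde is captured, and the hindered aldolate may revert by retro-aldol cleavage while it is being O-methylated. The fallback sets out from 1 and 2. Lactone 1 is deprotonated in the presence of Me3SiCl (LiN(i-Pr)2, THF, −78 °C) to give silyl ketene acetal F3. Aldehyde 2 is converted with HC(OMe)3 and TsOH in MeOH into dimethyl acetal F4. A Mukaiyama aldol-type addition of F3 to F4 (BF3·OEt2, CH2Cl2, −78 °C) should form the C2–C1 bond on the same convex face and deliver the benzylic methyl ether directly, rejoining the route at 4.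

Step 3. The 1,2-diol may suffer oxidative C–C cleavage, or the α-hydroxy ketone may undergo an acyloin shift under the oxidation conditions. The fallback sets out from 5. The cis-diol is condensed with Bu2SnO (toluene, reflux, removal of water) to give stannylene acetal F5. Brominolysis (Br2, CH2Cl2, molecular sieves, 25 °C) should oxidise only the oxygen-bearing C3–H carbon and rejoin the route at 6.

Further compounds
F1 | step 5 | bis(trimethylsilyl) ether of diol 10 | O=C1OC[C@](O[Si](C)(C)C)(Cc2ccc(OCc3ccccc3)c(OC)c2)[C@@]1(O[Si](C)(C)C)C(OC)c1cc(OCc2ccccc2)c(OCc2ccccc2)c(OCc2ccccc2)c1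
F2 | step 5 | bis(trimethylsilyl) ether of lactone 11 | COc1cc2c(cc1OCc1ccccc1)[C@H](c1cc(OCc3ccccc3)c(OCc3ccccc3)c(OCc3ccccc3)c1)[C@@]3(O[Si](C)(C)C)C(=O)OC[C@]3(O[Si](C)(C)C)C2
F3 | step 1 | trimethylsilyl ketene acetal of lactone 1, (6aS)-2,2-dimethyl-4-(trimethylsilyloxy)-6,6a-dihydrofuro[3,4-d][1,3]dioxole | C[Si](C)(C)OC1=C2OC(C)(C)O[C@H]2CO1
F4 | step 1 | 3,4,5-tris(benzyloxy)benzaldehyde dimethyl acetal | COC(OC)c1cc(OCc2ccccc2)c(OCc2ccccc2)c(OCc2ccccc2)c1
F5 | step 3 | dibutylstannylene acetal of cis-diol 5 | CCCC[Sn]1(CCCC)O[C@H]2COC(=O)[C@]2(O1)C(OC)c1cc(OCc2ccccc2)c(OCc2ccccc2)c(OCc2ccccc2)c1
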